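Ring C is cut at C4–C4a and O1–C2. Its C4–C3–C2 chain is the three-carbon enone unit of a chalcone, while ring A supplies C4a (its boron-bearing carbon) and O1 (the ortho phenol). One operation, a rhodium-catalysed asymmetric 1,4-arylation followed by hemiketal dehydration, forms both bonds, closes ring C as a 4H-chromene and sets C4 (S). The precursors are a benzyl-protected chalcone whose beta-aryl group is ring D carrying an ortho bromide (the later stilbene handle) and 4-benzyloxy-2-hydroxyphenylboronic acid. Hydroboration anti to ring D then sets C3 and C2, a Heck reaction installs the styryl arm, and debenzylation ends the synthesis.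

Key step: step 6

Configuration of the target: (2R,3S,4S). Ring B at C2 and ring D at C4 are cis, and the C3 hydroxyl is trans to both.

Assumption: the (R,R)-diene is taken to deliver the aryl group to the Re face of C-beta, as its facial model for enones predicts; if a first run shows the opposite sense, the (S,S)-ligand is used with nothing else changed.

Step 1
Reactants: 1 5-bromoresorcinol
Product: 2 1,3-bis(benzyloxy)-5-bromobenzene
Conditions: BnBr (2.2 equiv), K2CO3, DMF, 60 °C
Reagents that add atoms: benzyl bromide, BrCc1ccccc1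
Why: Williamson etherification of both phenols under carbonate conditions is routine and leaves the aryl bromide untouched.

Step 2
Reactants: 2 1,3-bis(benzyloxy)-5-bromobenzene
Product: 4 2,4-bis(benzyloxy)-6-bromobenzaldehyde, via aryl iminium chloride 3 (not isolated)
Conditions: POCl3, DMF, 0 to 75 °C; aq NaOAc
Reagents that add atoms: N,N-dimethylformamide, CN(C)C=O; water, O
Why: Vilsmeier–Haack formylation of a 1,3-dialkoxyarene should occur para to one ether, here at the carbon between bromine and a benzyloxy group and not at the more crowded carbon between the two ethers, and the iminium salt is hydrolysed on work-up.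

Step 3
Reactants: 4 2,4-bis(benzyloxy)-6-bromobenzaldehyde; 5 4-benzyloxyacetophenone
Product: 6 (E)-1-[4-(benzyloxy)phenyl]-3-[2,4-bis(benzyloxy)-6-bromophenyl]prop-2-en-1-one
Conditions: KOH (aq), EtOH/THF, rt
Reagents that add atoms: none
Why: Claisen–Schmidt condensation (aldol addition, then E1cB loss of water) of a methyl ketone with a non-enolisable aldehyde should give the thermodynamically favoured E enone.

Step 4
Reactants: 7 4-bromoresorcinol
Product: 8 5-(benzyloxy)-2-bromophenol
Conditions: BnBr (1.0 equiv), K2CO3, acetone, 50 °C; chromatography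
Reagents that add atoms: benzyl bromide, BrCc1ccccc1
Why: Williamson monoalkylation with one equivalent of benzyl bromide should favour the hydroxyl para to bromine, which is less hindered and more nucleophilic than the ortho hydroxyl that bromine shields and acidifies, and the bis-ether and the minor regioisomer are removed by chromatography.

Step 5
Reactants: 8 5-(benzyloxy)-2-bromophenol
Product: 11 [4-(benzyloxy)-2-hydroxyphenyl]boronic acid, via dilithio species 9 (not isolated), via lithium aryl(triisopropoxy)borate 10 (not isolated)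
Conditions: n-BuLi (2.2 equiv), THF, −78 °C; B(OiPr)3, −78 °C to rt; 1 M HCl
Reagents that add atoms: triisopropyl borate, CC(C)OB(OC(C)C)OC(C)C; water, O
Why: Deprotonation followed by bromine–lithium exchange gives the dilithio species, which is trapped by the borate ester and hydrolysed by acid, the standard route from 2-bromophenols to 2-hydroxyarylboronic acids, and the benzyl ether is inert at this temperature.

Step 6
Reactants: 6 (E)-1-[4-(benzyloxy)phenyl]-3-[2,4-bis(benzyloxy)-6-bromophenyl]prop-2-en-1-one; 11 [4-(benzyloxy)-2-hydroxyphenyl]boronic acid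
Product: 14 (4S)-7-(benzyloxy)-2-[4-(benzyloxy)phenyl]-4-[2,4-bis(benzyloxy)-6-bromophenyl]-4H-chromene, via beta-aryl ketone 12 (not isolated), via hemiketal 13 (not isolated)
Conditions: 11 (3 equiv, in portions), [RhCl(C2H4)2]2 (3 mol %), (1R,4R)-2,5-diphenylbicyclo[2.2.2]octa-2,5-diene (6.6 mol %), KOH (0.5 equiv), dioxane/H2O 10:1, 50 °C; then PPTS (10 mol %), 4 Å MS, toluene, 60 °C
Reagents that add atoms: none
Why: The aryl group passes from boron to a hydroxo complex of monovalent rhodium carrying the chiral diene, the aryl–rhodium bond adds across the enone at C-beta (forming C4–C4a), and water protonates the rhodium enolate to release ketone 12 and regenerate Rh–OH; this is the Hayashi–Miyaura asymmetric 1,4-addition, a reaction type known for 2-hydroxyarylboronic acids and enones with closure to 2-hydroxychromans and 4H-chromenes. Ring C then closes by 6-exo-trig attack of the phenol oxygen on the ketone carbonyl (forming O1–C2) to give hemiketal 13, whose C2 configuration does not matter because PPTS dehydrates it to the enol ether. C4 is the only stereocentre formed and is controlled by the C2-symmetric diene on rhodium, which should expose the Re face of C-beta (priorities ring D > C-alpha > H) and so give 4S. The ethylene complex is the rhodium source because cyclooctadiene would stay bound and catalyse a racemic background reaction. The step needs site selectivity on ring A, 1,4-addition without reaction at C–Br, and survival of the acid-labile C4–ring D bond: the position of boron fixes C4a, monovalent rhodium should not insert into the aryl bromide under these conditions, and only a weak acid is used for the dehydration. The slow insertion expected from the 2,6-disubstituted beta-aryl group is met by the active diene ligand, the excess of 11 (which also covers protodeboronation) and moderate heating.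

Step 7
Reactants: 14 (4S)-7-(benzyloxy)-2-[4-(benzyloxy)phenyl]-4-[2,4-bis(benzyloxy)-6-bromophenyl]-4H-chromene
Product: 16 (2R,3S,4S)-7-(benzyloxy)-2-[4-(benzyloxy)phenyl]-4-[2,4-bis(benzyloxy)-6-bromophenyl]chroman-3-ol, via C3 alkylborane 15 (not isolated)
Conditions: BH3·THF (3 equiv), THF, 0 °C to rt; then 30% H2O2, aq NaOAc, 0 °C to rt
Reagents that add atoms: hydrogen peroxide, OO
Why: In this hydroboration–oxidation borane should add syn across the enol ether with boron at C3 (beta to oxygen) from the face opposite the pseudo-axial ring D, so that H at C2 and, after oxidation with retention, OH at C3 lie anti to ring D and the 2,3-trans-3,4-trans flavan-3-ol results, as known for flav-2-enes, while the buffered peroxide limits base-induced ring opening of the beta-aryloxy borane.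

Step 8
Reactants: 17 3,4-bis(benzyloxy)benzaldehyde
Product: 18 1,2-bis(benzyloxy)-4-ethenylbenzene (3,4-dibenzyloxystyrene)
Conditions: Ph3PCH3Br, KOt-Bu, THF, 0 °C to rt
Reagents that add atoms: methyltriphenylphosphonium bromide, C[P+](c1ccccc1)(c1ccccc1)c1ccccc1.[Br-]
Why: Wittig methylenation of an aromatic aldehyde with the non-stabilised ylide is routine and the benzyl ethers are inert.

Step 9
Reactants: 16 (2R,3S,4S)-7-(benzyloxy)-2-[4-(benzyloxy)phenyl]-4-[2,4-bis(benzyloxy)-6-bromophenyl]chroman-3-ol; 18 1,2-bis(benzyloxy)-4-ethenylbenzene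
Product: 19 (2R,3S,4S)-7-(benzyloxy)-2-[4-(benzyloxy)phenyl]-4-[2,4-bis(benzyloxy)-6-[(E)-2-[3,4-bis(benzyloxy)phenyl]ethenyl]phenyl]chroman-3-ol
Conditions: 18 (1.5 equiv), Pd2(dba)3 (2.5 mol %), P(t-Bu)3·HBF4 (10 mol %), Cy2NMe, dioxane, 90 °C
Reagents that add atoms: none
Why: In this Mizoroki–Heck reaction zerovalent palladium with the bulky electron-rich phosphine should insert into the hindered C–Br bond, and syn insertion of the styrene at its terminal carbon followed by syn beta-hydride elimination gives the E-stilbene without touching the free secondary alcohol or the three stereocentres.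

Step 10
Reactants: 19 (2R,3S,4S)-7-(benzyloxy)-2-[4-(benzyloxy)phenyl]-4-[2,4-bis(benzyloxy)-6-[(E)-2-[3,4-bis(benzyloxy)phenyl]ethenyl]phenyl]chroman-3-ol
Product: 20 (2R,3S,4S)-4-[2-[(E)-2-(3,4-dihydroxyphenyl)ethenyl]-4,6-dihydroxyphenyl]-2-(4-hydroxyphenyl)chroman-3,7-diol (CNP0170061.1)
Conditions: BCl3 (12 equiv), pentamethylbenzene (18 equiv), CH2Cl2, −78 °C; MeOH quench
Reagents that add atoms: none
Why: Lewis-acid debenzylation with BCl3 at low temperature, with pentamethylbenzene as a non-basic scavenger of the benzyl cation, should cleave the six aryl benzyl ethers without reducing or benzylating the stilbene, which hydrogenolysis would not spare, and without ionising C2 or C4.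

Compound list
1 | 5-bromoresorcinol (5-bromobenzene-1,3-diol) | Oc1cc(O)cc(Br)c1 | starting material
2 | 1,3-bis(benzyloxy)-5-bromobenzene | Brc1cc(OCc2ccccc2)cc(OCc2ccccc2)c1 | intermediate
3 | N-[[2,4-bis(benzyloxy)-6-bromophenyl]methylidene]-N-methylmethanaminium chloride (aryl iminium chloride, not isolated) | C[N+](C)=Cc1c(OCc2ccccc2)cc(OCc2ccccc2)cc1Br.[Cl-] | intermediate
4 | 2,4-bis(benzyloxy)-6-bromobenzaldehyde | O=Cc1c(OCc2ccccc2)cc(OCc2ccccc2)cc1Br | intermediate
5 | 4-benzyloxyacetophenone (1-[4-(benzyloxy)phenyl]ethan-1-one) | CC(=O)c1ccc(OCc2ccccc2)cc1 | starting material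
6 | (E)-1-[4-(benzyloxy)phenyl]-3-[2,4-bis(benzyloxy)-6-bromophenyl]prop-2-en-1-one | O=C(/C=C/c1c(OCc2ccccc2)cc(OCc2ccccc2)cc1Br)c1ccc(OCc2ccccc2)cc1 | intermediate
7 | 4-bromoresorcinol (4-bromobenzene-1,3-diol) | Oc1ccc(Br)c(O)c1 | starting material
8 | 5-(benzyloxy)-2-bromophenol | Oc1cc(OCc2ccccc2)ccc1Br | intermediate
9 | lithium 5-(benzyloxy)-2-lithiophenolate (dilithio species, not isolated) | [Li]Oc1cc(OCc2ccccc2)ccc1[Li] | intermediate
10 | lithium [4-(benzyloxy)-2-(lithiooxy)phenyl]tri(propan-2-yloxy)borate (not isolated) | [Li+].CC(C)O[B-](OC(C)C)(OC(C)C)c1ccc(OCc2ccccc2)cc1O[Li] | intermediate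
11 | [4-(benzyloxy)-2-hydroxyphenyl]boronic acid | OB(O)c1ccc(OCc2ccccc2)cc1O | intermediate
12 | (3S)-3-[4-(benzyloxy)-2-hydroxyphenyl]-1-[4-(benzyloxy)phenyl]-3-[2,4-bis(benzyloxy)-6-bromophenyl]propan-1-one (not isolated) | O=C(C[C@H](c1c(OCc2ccccc2)cc(OCc2ccccc2)cc1Br)c1ccc(OCc2ccccc2)cc1O)c1ccc(OCc2ccccc2)cc1 | intermediate
13 | (4S)-7-(benzyloxy)-2-[4-(benzyloxy)phenyl]-4-[2,4-bis(benzyloxy)-6-bromophenyl]chroman-2-ol, both C2 epimers (not isolated) | OC1(c2ccc(OCc3ccccc3)cc2)C[C@H](c2c(OCc3ccccc3)cc(OCc3ccccc3)cc2Br)c2ccc(OCc3ccccc3)cc2O1 | intermediate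
14 | (4S)-7-(benzyloxy)-2-[4-(benzyloxy)phenyl]-4-[2,4-bis(benzyloxy)-6-bromophenyl]-4H-chromene | C1(c2ccc(OCc3ccccc3)cc2)=C[C@H](c2c(OCc3ccccc3)cc(OCc3ccccc3)cc2Br)c2ccc(OCc3ccccc3)cc2O1 | intermediate
15 | [(2S,3S,4S)-7-(benzyloxy)-2-[4-(benzyloxy)phenyl]-4-[2,4-bis(benzyloxy)-6-bromophenyl]chroman-3-yl]borane, boron at C3 anti to ring D and cis to H at C2 (not isolated) | c1ccccc1COc1ccc([C@H]2Oc3cc(OCc4ccccc4)ccc3[C@@H](c3c(OCc4ccccc4)cc(OCc4ccccc4)cc3Br)[C@@H]2B)cc1 | intermediate
16 | (2R,3S,4S)-7-(benzyloxy)-2-[4-(benzyloxy)phenyl]-4-[2,4-bis(benzyloxy)-6-bromophenyl]chroman-3-ol | c1ccccc1COc1ccc([C@H]2Oc3cc(OCc4ccccc4)ccc3[C@@H](c3c(OCc4ccccc4)cc(OCc4ccccc4)cc3Br)[C@@H]2O)cc1 | intermediate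
17 | 3,4-bis(benzyloxy)benzaldehyde | O=Cc1ccc(OCc2ccccc2)c(OCc2ccccc2)c1 | starting material
18 | 1,2-bis(benzyloxy)-4-ethenylbenzene (3,4-dibenzyloxystyrene) | C=Cc1ccc(OCc2ccccc2)c(OCc2ccccc2)c1 | intermediate
19 | (2R,3S,4S)-7-(benzyloxy)-2-[4-(benzyloxy)phenyl]-4-[2,4-bis(benzyloxy)-6-[(E)-2-[3,4-bis(benzyloxy)phenyl]ethenyl]phenyl]chroman-3-ol | c1ccccc1COc1ccc([C@H]2Oc3cc(OCc4ccccc4)ccc3[C@@H](c3c(OCc4ccccc4)cc(OCc4ccccc4)cc3/C=C/c3ccc(OCc4ccccc4)c(OCc4ccccc4)c3)[C@@H]2O)cc1 | intermediate
20 | (2R,3S,4S)-4-[2-[(E)-2-(3,4-dihydroxyphenyl)ethenyl]-4,6-dihydroxyphenyl]-2-(4-hydroxyphenyl)chroman-3,7-diol | Oc1ccc([C@H]2Oc3cc(O)ccc3[C@@H](c3c(O)cc(O)cc3/C=C/c3ccc(O)c(O)c3)[C@@H]2O)cc1 | target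

Total step count: 10. Longest linear sequence: 7 steps (steps 1, 2, 3, 6, 7, 9, 10).

Steps most likely to fail

Step 6. The process at risk is protodeboronation of the electron-rich boronic acid outrunning insertion into an enone whose beta-aryl group is 2,6-disubstituted, or incomplete facial discrimination at C-beta. The fallback sets out from 4, 5 and 8 and returns at 14; it closes the same ring through an ortho-quinone methide, forming C3–C4 and O1–C2 instead. Dilithio species 9, made from 8 as in step 5, is added to aldehyde 4 at −78 °C to give racemic [4-(benzyloxy)-2-hydroxyphenyl][2,4-bis(benzyloxy)-6-bromophenyl]methanol F1. Ketone 5 is converted with NH2OH·HCl and NaOAc into 1-[4-(benzyloxy)phenyl]ethan-1-one oxime F2, and reductive acylation (Fe powder, Ac2O, AcOH) gives N-[1-[4-(benzyloxy)phenyl]ethenyl]acetamide F3. A BINOL-derived chiral phosphoric acid with molecular sieves in CH2Cl2 dehydrates F1 to the ortho-quinone methide; F3 adds to its exocyclic carbon within the hydrogen-bonded ion pair and the phenol oxygen traps the N-acyliminium ion, which should give N-[(4S)-7-(benzyloxy)-2-[4-(benzyloxy)phenyl]-4-[2,4-bis(benzyloxy)-6-bromophenyl]chroman-2-yl]acetamide F4. PPTS in warm toluene then expels acetamide to give 14. The enantiomer of the acid that leads to 4S is chosen in a trial run.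

Step 10. The process at risk is acid-triggered chemistry of the electron-rich stilbene (protonation, cyclisation, loss of E geometry) while six benzyl ethers are cleaved by a Lewis acid. The fallback sets out from 16 and returns at 20; it moves the Lewis-acid step to a stage without the alkene and ends with a non-acidic deprotection. Compound 16 is debenzylated with BCl3 and pentamethylbenzene at −78 °C to (2R,3S,4S)-4-(2-bromo-4,6-dihydroxyphenyl)-2-(4-hydroxyphenyl)chroman-3,7-diol F5. Ac2O, pyridine and DMAP give (2R,3S,4S)-7-acetoxy-2-(4-acetoxyphenyl)-4-(2,4-diacetoxy-6-bromophenyl)chroman-3-yl acetate F6. Heck coupling under the conditions of step 9 with 3,4-diacetoxystyrene F7 should give the heptaacetate of the target F8, and methanolysis (catalytic K2CO3, MeOH, 0 °C, argon) releases 20.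

Step 9. The process at risk is sluggish oxidative addition and insertion at the bromide next to the diarylmethine carbon, with hydrodebromination or branched insertion of the electron-rich styrene competing. The fallback sets out from 16 and 18 and returns at 19; it replaces carbopalladation by transmetalation, so that alkene geometry and regiochemistry are fixed in the coupling partner. Cross-metathesis of 18 with vinylboronic acid pinacol ester (second-generation Grubbs catalyst (H2IMes)(PCy3)Cl2Ru=CHPh, CH2Cl2, 40 °C) should give (E)-2-[3,4-bis(benzyloxy)phenyl]ethenylboronic acid pinacol ester F9. Suzuki–Miyaura coupling of F9 with 16 (Pd(OAc)2, SPhos, K3PO4, toluene/H2O, 80 °C) gives 19.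

Further compounds
F1 | step 6 | [4-(benzyloxy)-2-hydroxyphenyl][2,4-bis(benzyloxy)-6-bromophenyl]methanol (racemic) | OC(c1ccc(OCc2ccccc2)cc1O)c1c(OCc2ccccc2)cc(OCc2ccccc2)cc1Br
F2 | step 6 | 1-[4-(benzyloxy)phenyl]ethan-1-one oxime | CC(=NO)c1ccc(OCc2ccccc2)cc1
F3 | step 6 | N-[1-[4-(benzyloxy)phenyl]ethenyl]acetamide | C=C(NC(C)=O)c1ccc(OCc2ccccc2)cc1
F4 | step 6 | N-[(4S)-7-(benzyloxy)-2-[4-(benzyloxy)phenyl]-4-[2,4-bis(benzyloxy)-6-bromophenyl]chroman-2-yl]acetamide (both C2 epimers) | CC(=O)NC1(c2ccc(OCc3ccccc3)cc2)C[C@H](c2c(OCc3ccccc3)cc(OCc3ccccc3)cc2Br)c2ccc(OCc3ccccc3)cc2O1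
F5 | step 10 | (2R,3S,4S)-4-(2-bromo-4,6-dihydroxyphenyl)-2-(4-hydroxyphenyl)chroman-3,7-diol | Oc1ccc([C@H]2Oc3cc(O)ccc3[C@@H](c3c(O)cc(O)cc3Br)[C@@H]2O)cc1
F6 | step 10 | (2R,3S,4S)-7-acetoxy-2-(4-acetoxyphenyl)-4-(2,4-diacetoxy-6-bromophenyl)chroman-3-yl acetate | CC(=O)Oc1ccc([C@H]2Oc3cc(OC(C)=O)ccc3[C@@H](c3c(OC(C)=O)cc(OC(C)=O)cc3Br)[C@@H]2OC(C)=O)cc1
F7 | step 10 | 3,4-diacetoxystyrene (4-ethenyl-1,2-phenylene diacetate) | C=Cc1ccc(OC(C)=O)c(OC(C)=O)c1
F8 | step 10 | (2R,3S,4S)-7-acetoxy-2-(4-acetoxyphenyl)-4-[2,4-diacetoxy-6-[(E)-2-(3,4-diacetoxyphenyl)ethenyl]phenyl]chroman-3-yl acetate | CC(=O)Oc1ccc([C@H]2Oc3cc(OC(C)=O)ccc3[C@@H](c3c(OC(C)=O)cc(OC(C)=O)cc3/C=C/c3ccc(OC(C)=O)c(OC(C)=O)c3)[C@@H]2OC(C)=O)cc1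
F9 | step 9 | (E)-2-[3,4-bis(benzyloxy)phenyl]ethenylboronic acid pinacol ester | CC1(C)OB(/C=C/c2ccc(OCc3ccccc3)c(OCc3ccccc3)c2)OC1(C)C
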